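**Retrosynthetic overview**
1. Target ⇐ Swern oxidation of the 11,12-diol; the diol and the C9 stereocentre ⇐ α-face hydroboration of a C9 exocyclic methylene.
2. Key disconnection: the C1–O ester bond, closed by a Z-selective carbene-catalysed redox esterification of the hindered 1β-alcohol with 3-phenylprop-2-ynal.
3. The 1β-alcohol with the C3=C4 dimethyl alkene ⇐ trans-fused ene-dione (MeMgBr at C4, SmI2 removal of the C4 oxygen with alkene shift, NaBH4 at C1).
4. Decalin ⇐ one enantioselective Diels–Alder reaction between a para-quinone monoketal (from oxidative dearomatisation of 2,5-dimethylphenol, whose oxygen becomes the C1 oxygen) and a vinylallene.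
5. Ring order: ring A is carried in from the phenol; ring B is closed in the cycloaddition, which also creates the quaternary C10.

Assumption: the bicyclic core ("decala-") is numbered as in drimanes (ring A C1–C5/C10, ring B C5–C10, C11 on C9, C12 on C8, β = face of the C10 methyl), and the hand of the BINOL titanium catalyst of step 3 that gives the enantiomer drawn is fixed in a first screen.

**Step 1**
Reactants: 1 2,5-dimethylphenol
Product: 3 4,4-dimethoxy-2,5-dimethylcyclohexa-2,5-dien-1-one, via 4-methoxy-2,5-dimethylphenol 2 (not isolated)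
Conditions: PhI(OAc)2 (2.2 equiv), MeOH, 0 °C to rt
Reagents that add atoms: methanol (CO)
Why: Hypervalent-iodine oxidative dearomatisation of a para-unsubstituted phenol (two successive two-electron oxidations, each with methanol capture at the para carbon) gives the para-quinone monoketal, in which a single carbonyl is left to steer the cycloaddition; no stereocentre is formed.

**Step 2**
Reactants: 4 4-chlorobut-2-yn-1-ol
Product: 6 2-ethenylbuta-2,3-dien-1-yl acetate, via bromomagnesium 2-ethenylbuta-2,3-dien-1-olate 5 (not isolated)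
Conditions: CH2=CHMgBr (2.2 equiv), CuBr·SMe2 (10 mol %), THF, −78 to 0 °C; then Ac2O, 0 °C
Reagents that add atoms: vinylmagnesium bromide (C=C[Mg]Br), acetic anhydride (CC(=O)OC(C)=O)
Why: Copper-catalysed SN2′ substitution of the propargylic chloride by the vinyl Grignard reagent (the first equivalent only deprotonates the alcohol) gives the vinylallene, and the magnesium alkoxide is acetylated in the same flask; no stereocentre is formed.

**Step 3**
Reactants: 3 4,4-dimethoxy-2,5-dimethylcyclohexa-2,5-dien-1-one; 6 2-ethenylbuta-2,3-dien-1-yl acetate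
Product: 7 cis-fused adduct 12-acetoxy-4,4-dimethoxy-3,10β-dimethyl-5β-H-decala-2,7,9(11)-trien-1-one
Conditions: TiCl2(OiPr)2/BINOL (1:1, 20 mol %; the BINOL enantiomer that gives 7), 4 Å molecular sieves, 6 (1.5 equiv), CH2Cl2, −30 °C to rt
Reagents that add atoms: none
Why: Chiral-Lewis-acid-catalysed Diels–Alder reaction of the α-methyl enone arm of the quinone monoketal: the titanium-bound C1 carbonyl makes C5 the electrophilic β-carbon, which takes the nucleophilic vinyl terminus (C6), so the unhindered sp carbon of the allene (C9) bonds to C10 and closes ring B, while the BINOLate shields one face and thereby sets the quaternary C10 (C5 comes out cis and is corrected in step 4).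

**Step 4**
Reactants: 7 cis-fused adduct 12-acetoxy-4,4-dimethoxy-3,10β-dimethyl-5β-H-decala-2,7,9(11)-trien-1-one
Product: 9 trans-fused ene-dione 12-acetoxy-3,10β-dimethyl-5α-H-decala-2,7,9(11)-triene-1,4-dione, via cis-fused ene-dione 8 (not isolated)
Conditions: TsOH·H2O (10 mol %), acetone/H2O (10:1), rt; then DBU (0.3 equiv), CH2Cl2, rt
Reagents that add atoms: water (O)
Why: Acid-catalysed ketal hydrolysis unveils the C4 ketone, and base-mediated enolisation then epimerises C5 (now α to a carbonyl) to the trans ring fusion expected to be thermodynamically favoured for an angular-methyl ene-dione with flattened rings; residual cis isomer is re-equilibrated.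

**Step 5**
Reactants: 9 trans-fused ene-dione 12-acetoxy-3,10β-dimethyl-5α-H-decala-2,7,9(11)-triene-1,4-dione
Product: 11 diacetate 4β,12-diacetoxy-3,4α,10β-trimethyl-5α-H-decala-2,7,9(11)-trien-1-one, via bromomagnesium C4 alkoxide 10 (not isolated)
Conditions: MeMgBr (1.1 equiv), THF, −78 °C; then Ac2O (3 equiv), DMAP (10 mol %), −78 to 0 °C
Reagents that add atoms: methylmagnesium bromide (C[Mg]Br), acetic anhydride (CC(=O)OC(C)=O)
Why: Chemoselective Grignard 1,2-addition to the less hindered C4 carbonyl (C1 is neopentylic, and ketone addition at −78 °C outruns attack on the acetate) followed by in-flask O-acetylation; attack anti to the 10β-methyl gives mainly the 4β-acetate, but C4 becomes sp2 in step 6, so both epimers converge.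

**Step 6**
Reactants: 11 diacetate 4β,12-diacetoxy-3,4α,10β-trimethyl-5α-H-decala-2,7,9(11)-trien-1-one
Product: 13 alcohol 12-acetoxy-3,4,10β-trimethyl-5α-H-decala-3,7,9(11)-trien-1β-ol, via C1 ketone 12 (not isolated)
Conditions: SmI2 (2.5 equiv), THF/MeOH (10:1), −78 °C; then NaBH4 (2 equiv), −78 to −30 °C
Reagents that add atoms: none
Why: Samarium diiodide reductive elimination of the γ-acetoxy group of the enone gives a dienolate that is protonated kinetically at C2, which places the tetrasubstituted alkene at C3=C4, and borohydride reduction of the resulting ketone by axial attack on the α face (anti to the axial 10β-methyl) sets the equatorial 1β-hydroxyl.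

**Step 7**
Reactants: 13 alcohol 12-acetoxy-3,4,10β-trimethyl-5α-H-decala-3,7,9(11)-trien-1β-ol; 14 3-phenylprop-2-ynal
Product: 15 ester 12-acetoxy-3,4,10β-trimethyl-5α-H-decala-3,7,9(11)-trien-1β-yl (Z)-3-phenylprop-2-enoate
Conditions: 2-(2,6-diisopropylphenyl)-6,7-dihydro-5H-pyrrolo[2,1-c][1,2,4]triazol-2-ium tetrafluoroborate (10 mol %), iPr2NEt (10 mol %), 2,4,6-tri-tert-butylphenol (20 mol %), 14 (1.5 equiv), 4 Å molecular sieves, toluene, −20 to 0 °C
Reagents that add atoms: none
Why: Proposed new method: a Z-selective carbene-catalysed redox esterification forms the C1–O acyl bond and the Z alkene together — the triazolylidene adds to ynal 14, the Breslow-type intermediate is protonated at the phenyl-bearing carbon to an azolium allenol, the bulky phenol then protonates the central allene carbon from the side away from phenyl (kinetic control, which puts acyl and phenyl cis), and the resulting (Z)-cinnamoyl azolium, kept cold with only a hindered amine present so that no addition–elimination can scramble the alkene, acylates the 1β-hydroxyl and releases the carbene; the closest known reaction type is the carbene-catalysed redox esterification of alkynyl aldehydes with alcohols, which delivers E-enoates, so Z selectivity and acyl transfer to a neopentylic secondary alcohol are the untested points, and no sp3 stereocentre is touched.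

**Step 8**
Reactants: 15 ester 12-acetoxy-3,4,10β-trimethyl-5α-H-decala-3,7,9(11)-trien-1β-yl (Z)-3-phenylprop-2-enoate
Product: 17 diol 11,12-dihydroxy-3,4,10β-trimethyl-5α,9α-H-decala-3,7-dien-1β-yl (Z)-3-phenylprop-2-enoate, via C11 alkylborane 16 (not isolated)
Conditions: 9-BBN (1.5 equiv), THF, 0 to 40 °C; then 2 M NaOH, 30 % H2O2, 0 °C
Reagents that add atoms: hydrogen peroxide (OO)
Why: Hydroboration–oxidation: 9-BBN adds only to the terminal exocyclic methylene of the diene (boron at C11) and delivers hydrogen to C9 from the α face, opposite the axial 10β-methyl and the 1β-ester, which sets 9α-H with the CH2OH group β, and the alkaline peroxide work-up also cleaves the primary allylic acetate while the hindered, conjugated secondary ester survives.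

**Step 9**
Reactants: 17 diol 11,12-dihydroxy-3,4,10β-trimethyl-5α,9α-H-decala-3,7-dien-1β-yl (Z)-3-phenylprop-2-enoate
Product: 18 target 11,12-dioxo-3,4,10β-trimethyl-5α,9α-H-decala-3,7-dien-1β-yl (Z)-3-phenylprop-2-enoate (CNP0241745.1)
Conditions: (COCl)2, DMSO, CH2Cl2, −78 °C; then Et3N, −78 to −40 °C
Reagents that add atoms: none
Why: Swern oxidation activates both primary alcohols of the 11,12-diol at once, so no lactol or lactone can form, and elimination with triethylamine below −40 °C leaves the base-sensitive C9 stereocentre and the Z-enoate untouched, the standard way to reach polygodial-type ene-dialdehydes.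

**Compound list**
1 | 2,5-dimethylphenol | Cc1ccc(C)c(O)c1 | starting material
2 | 4-methoxy-2,5-dimethylphenol | Cc1cc(OC)c(C)cc1O | intermediate
3 | 4,4-dimethoxy-2,5-dimethylcyclohexa-2,5-dien-1-one | O=C1C(C)=CC(OC)(OC)C(C)=C1 | intermediate
4 | 4-chlorobut-2-yn-1-ol | OCC#CCCl | starting material
5 | bromomagnesium 2-ethenylbuta-2,3-dien-1-olate | C=CC(=C=C)CO[Mg]Br | intermediate
6 | 2-ethenylbuta-2,3-dien-1-yl acetate | CC(=O)OCC(C=C)=C=C | intermediate
7 | cis-fused adduct: 12-acetoxy-4,4-dimethoxy-3,10β-dimethyl-5β-H-decala-2,7,9(11)-trien-1-one | CC=1C(OC)(OC)[C@H]2CC=C(COC(C)=O)C(=C)[C@@]2(C)C(=O)C=1 | intermediate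
8 | cis-fused ene-dione: 12-acetoxy-3,10β-dimethyl-5β-H-decala-2,7,9(11)-triene-1,4-dione | CC=1C(=O)[C@H]2CC=C(COC(C)=O)C(=C)[C@@]2(C)C(=O)C=1 | intermediate
9 | trans-fused ene-dione: 12-acetoxy-3,10β-dimethyl-5α-H-decala-2,7,9(11)-triene-1,4-dione | CC=1C(=O)[C@@H]2CC=C(COC(C)=O)C(=C)[C@@]2(C)C(=O)C=1 | intermediate
10 | bromomagnesium C4 alkoxide of 12-acetoxy-4β-hydroxy-3,4α,10β-trimethyl-5α-H-decala-2,7,9(11)-trien-1-one (major C4 epimer) | CC=1[C@](C)(O[Mg]Br)[C@@H]2CC=C(COC(C)=O)C(=C)[C@@]2(C)C(=O)C=1 | intermediate
11 | diacetate: 4β,12-diacetoxy-3,4α,10β-trimethyl-5α-H-decala-2,7,9(11)-trien-1-one (major C4 epimer) | CC=1[C@](C)(OC(C)=O)[C@@H]2CC=C(COC(C)=O)C(=C)[C@@]2(C)C(=O)C=1 | intermediate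
12 | C1 ketone: 12-acetoxy-3,4,10β-trimethyl-5α-H-decala-3,7,9(11)-trien-1-one | CC1=C(C)[C@@H]2CC=C(COC(C)=O)C(=C)[C@@]2(C)C(=O)C1 | intermediate
13 | alcohol: 12-acetoxy-3,4,10β-trimethyl-5α-H-decala-3,7,9(11)-trien-1β-ol | CC1=C(C)[C@@H]2CC=C(COC(C)=O)C(=C)[C@@]2(C)[C@H](O)C1 | intermediate
14 | 3-phenylprop-2-ynal | O=CC#Cc1ccccc1 | starting material
15 | ester: 12-acetoxy-3,4,10β-trimethyl-5α-H-decala-3,7,9(11)-trien-1β-yl (Z)-3-phenylprop-2-enoate | CC1=C(C)[C@@H]2CC=C(COC(C)=O)C(=C)[C@@]2(C)[C@H](OC(=O)/C=C\c2ccccc2)C1 | intermediate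
16 | C11 alkylborane: 11-(9-borabicyclo[3.3.1]nonan-9-yl) derivative of 15 (9α-H) | CC1=C(C)[C@@H]2CC=C(COC(C)=O)[C@H](CB3C4CCCC3CCC4)[C@@]2(C)[C@H](OC(=O)/C=C\c2ccccc2)C1 | intermediate
17 | diol: 11,12-dihydroxy-3,4,10β-trimethyl-5α,9α-H-decala-3,7-dien-1β-yl (Z)-3-phenylprop-2-enoate | CC1=C(C)[C@@H]2CC=C(CO)[C@H](CO)[C@@]2(C)[C@H](OC(=O)/C=C\c2ccccc2)C1 | intermediate
18 | 11,12-dioxo-3,4,10β-trimethyl-5α,9α-H-decala-3,7-dien-1β-yl (Z)-3-phenylprop-2-enoate (CNP0241745.1) | CC1=C(C)[C@@H]2CC=C(C=O)[C@H](C=O)[C@@]2(C)[C@H](OC(=O)/C=C\c2ccccc2)C1 | target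

**Step count**
Total steps: 9. Longest linear sequence: 8 steps (steps 1, 3, 4, 5, 6, 7, 8, 9 from 1; equally steps 2 to 9 from 4).

**Three steps most likely to fail**

Step 3. An allenic diene and an α-methylated quinone monoketal have not been paired under a chiral titanium catalyst, so rate, orientation and enantiomeric excess are uncertain. Fallback: starting from 3 and 6, the cycloaddition is run without catalyst (toluene, 110 °C, sealed tube), which gives the cis-fused adduct as a racemate, that is 7 together with the mirror-image adduct F1. The two are separated by preparative chromatography on a chiral stationary phase, and the route is rejoined at 7.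

Step 7. This is the proposed new step; leakage to the E ester and slow acyl transfer to the hindered alcohol are the risks. Fallback with known chemistry: starting from 13, Steglich esterification with phenylpropiolic acid (DCC, DMAP, CH2Cl2, 0 °C) gives the phenylpropiolate ester F2. Cis-selective semi-hydrogenation of the alkyne (H2 1 atm, Pd/CaCO3 poisoned with Pb(OAc)2, quinoline, EtOAc) then returns to the route at 15.

Step 8. The alkaline peroxide work-up has to cleave the acetate without touching the cinnamate, and the borane must ignore the enoate. Fallback: starting from 13, hydroboration–oxidation is done before the ester is made (9-BBN, then NaOH/H2O2), giving the 1β,11,12-triol F3. The two primary hydroxyls are silylated (Et3SiCl, imidazole, CH2Cl2, −40 °C) to the bis(triethylsilyl) ether F4. The remaining 1β-hydroxyl is esterified as in step 7 to the bis-silylated cinnamate F5. Swern oxidation, which converts primary triethylsilyl ethers directly into aldehydes, comes back to the route at 18.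

**Further compounds**
F1 | step 3 | mirror-image adduct (enantiomer of 7) | CC=1C(OC)(OC)[C@@H]2CC=C(COC(C)=O)C(=C)[C@]2(C)C(=O)C=1
F2 | step 7 | phenylpropiolate ester: 12-acetoxy-3,4,10β-trimethyl-5α-H-decala-3,7,9(11)-trien-1β-yl 3-phenylprop-2-ynoate | CC1=C(C)[C@@H]2CC=C(COC(C)=O)C(=C)[C@@]2(C)[C@H](OC(=O)C#Cc2ccccc2)C1
F3 | step 8 | 1β,11,12-triol: 3,4,10β-trimethyl-5α,9α-H-decala-3,7-diene-1β,11,12-triol | CC1=C(C)[C@@H]2CC=C(CO)[C@H](CO)[C@@]2(C)[C@H](O)C1
F4 | step 8 | bis(triethylsilyl) ether: 11,12-bis(triethylsilyloxy)-3,4,10β-trimethyl-5α,9α-H-decala-3,7-dien-1β-ol | CC1=C(C)[C@@H]2CC=C(CO[Si](CC)(CC)CC)[C@H](CO[Si](CC)(CC)CC)[C@@]2(C)[C@H](O)C1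
F5 | step 8 | bis-silylated cinnamate: 11,12-bis(triethylsilyloxy)-3,4,10β-trimethyl-5α,9α-H-decala-3,7-dien-1β-yl (Z)-3-phenylprop-2-enoate | CC1=C(C)[C@@H]2CC=C(CO[Si](CC)(CC)CC)[C@H](CO[Si](CC)(CC)CC)[C@@]2(C)[C@H](OC(=O)/C=C\c2ccccc2)C1
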